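**Plan**

1. Numbering: hydrindane C1–C7a (C1 carries the side chain, C4 the gem-dimethyl group, C7a the angular methyl, C3a is the ring-fusion CH); C8 = alkene carbon, C9 = CH(CH2OAc), C10 = CH2OAc; lactone C2′(=O), C3′(OH), C4′, C5′H2.
2. Retrosynthesis: cut the acetate C–O, then the lactone O–C2′ and C3′–C4′ (syn-aldol with glyoxylate), then C8–C9 (alkenylcopper 1,4-addition), then C6–C7 and C3a–C4 together (six-membered ring opened to a cyclopentanone plus prenal), then C7a–C7 and C1–vinyl (conjugate addition/enolate alkylation of 2-methylcyclopent-2-en-1-one).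
3. Enabling feature: ring atoms C4(CH3)2–C5–C6 are an intact prenyl unit held between the C7 methylene on quaternary C7a and the ring-fusion carbon C3a, so a C7–boron bond can take up the carbene carbon of prenal (C6) and the resulting α-boryl prenyl unit can hand its γ-carbon C4 to a C3a ketone.
4. Forward: five-membered ring first (commercial enone), six-membered ring by the boron-relayed annulation, helpers removed (boron expelled; C3a–OH and C5=C6 by dehydration/hydrogenation; vinyl unmasked to acetyl), then the side chain joined at C8–C9 and the lactone closed last.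
5. Stereochemistry: C1 from copper-catalysed asymmetric conjugate addition, C7a from trans enolate alkylation, C3a from hydrogenation anti to the angular methyl, C9/C4′/C3′ from one (S)-4-benzyloxazolidin-2-one auxiliary (1,4-addition, then syn-aldol).

Key step: step 4

Remark: in step 1 the antipode of the chiral ligand is the one that delivers the 3R adduct; boronic acid 6 is carried on crude.

**Route**

Step 1
Reactants: 1 2-methylcyclopent-2-en-1-one; 2 vinylmagnesium bromide; 3 2-(iodomethyl)-4,4,5,5-tetramethyl-1,3,2-dioxaborolane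
Product: 5 (2R,3R)-3-ethenyl-2-methyl-2-[(4,4,5,5-tetramethyl-1,3,2-dioxaborolan-2-yl)methyl]cyclopentan-1-one, via magnesium enolate 4 (not isolated)
Conditions: Cu(OTf)2 (5 mol%), chiral N-heterocyclic carbene ligand from a C2-symmetric 4,5-diphenylimidazolinium salt (6 mol%), Et2O, −30 °C; then 3, DMPU, −30 °C to rt
Reagents that add atoms: none
Why: Copper-catalysed asymmetric conjugate addition of a Grignard reagent to an α-substituted cyclic enone followed by enolate alkylation, in which the chiral copper–carbene complex delivers vinyl to one enantioface of the β-carbon (C1 of the target, R) and the trisubstituted magnesium enolate 4 is C-alkylated by the α-iodo boronate anti to the new vinyl group, which sets the quaternary centre C7a with CH2B trans to vinyl.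

Step 2
Reactants: 5 (2R,3R)-3-ethenyl-2-methyl-2-[(4,4,5,5-tetramethyl-1,3,2-dioxaborolan-2-yl)methyl]cyclopentan-1-one
Product: 6 {[(1R,2R)-2-ethenyl-1-methyl-5-oxocyclopentyl]methyl}boronic acid
Conditions: NaIO4, NH4OAc, acetone/H2O (1:1), rt
Reagents that add atoms: water, O
Why: Periodate cleavage of the pinacol diol drives hydrolysis of the boronic ester to the free boronic acid, the boron species that is Lewis acidic enough to react with a diazo compound, and no stereocentre is touched.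

Step 3
Reactants: 7 3-methylbut-2-enal (prenal)
Product: 8 N′-[(1E)-3-methylbut-2-en-1-ylidene]-4-methylbenzenesulfonohydrazide
Conditions: TsNHNH2, MeOH, 0 °C to rt
Reagents that add atoms: 4-methylbenzenesulfonohydrazide, NNS(=O)(=O)c1ccc(C)cc1
Why: Hydrazone condensation of the enal with tosylhydrazide should give the E-hydrazone, the Bamford–Stevens precursor of the diazoalkene.

Step 4
Reactants: 6 {[(1R,2R)-2-ethenyl-1-methyl-5-oxocyclopentyl]methyl}boronic acid; 8 N′-[(1E)-3-methylbut-2-en-1-ylidene]-4-methylbenzenesulfonohydrazide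
Product: 12 (1R,3aS,7aR)-1-ethenyl-4,4,7a-trimethyl-1,2,3,4,7,7a-hexahydro-3aH-inden-3a-ol (cis ring fusion, OH cis to the angular methyl), via diazoalkene 9 (not isolated), via allylboronic acid 10 (not isolated), via borate ester 11 (not isolated)
Conditions: K2CO3 (2.5 equiv), 8 (1.5 equiv), 1,4-dioxane, 110 °C; aqueous work-up
Reagents that add atoms: none
Why: Proposed new method: K2CO3 converts 8 into diazoalkene 9 (Bamford–Stevens), whose carbon adds to the vacant boron orbital of 6, and the C7 methylene then shifts from boron to carbon with loss of N2 (C6–C7 bond) to give the α-substituted γ,γ-dimethylallylboronic acid 10, which transfers its γ-carbon C4 to the C3a ketone through a closed six-centre boat transition state (B–O contact across the forming ring, bicyclo[2.2.2]-like) with allyl shift to C5=C6 (C3a–C4 bond). The closest known reaction types are the Barluenga–Valdés reductive coupling of tosylhydrazones with alkylboronic acids, the domino cyclisations in which allylboronic acids generated this way are trapped by a tethered carbonyl or nitrile group, and intramolecular carbonyl allylboration. The six-membered ring is closed by 6-exo-trig attack of the allyl γ-carbon on the carbonyl carbon (SE2′ with all three allyl carbons in the ring, so the new ring double bond is cis). The only new stereocentre that survives work-up, the C3a carbinol, is fixed by the two-atom tether C7–C7a, which can deliver C4 only to the carbonyl face syn to C7 (cis fusion), and it is erased again in step 5, while the boron-bearing C6 centre of 10 is destroyed in the allyl shift. The step needs cyclisation to outrun protodeboronation of 10 and needs γ- and not α-attack: the ketone held five atoms from C4 should secure the first, α-attack would need a four-membered ring, and the unactivated C1 vinyl group offers no competing pathway.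

Step 5
Reactants: 12 (1R,3aS,7aR)-1-ethenyl-4,4,7a-trimethyl-1,2,3,4,7,7a-hexahydro-3aH-inden-3a-ol
Product: 13 (1R,7aR)-1-ethenyl-4,4,7a-trimethyl-2,4,7,7a-tetrahydro-1H-indene
Conditions: Burgess reagent, toluene, 60 °C
Reagents that add atoms: none
Why: Burgess dehydration (syn-elimination through the sulfamate) can give only the C3=C3a alkene because C4 and C7a are quaternary and only C3 carries β-hydrogens, and it removes the transient C3a stereocentre.

Step 6
Reactants: 13 (1R,7aR)-1-ethenyl-4,4,7a-trimethyl-2,4,7,7a-tetrahydro-1H-indene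
Product: 14 1-[(1S,7aR)-4,4,7a-trimethyl-2,4,7,7a-tetrahydro-1H-inden-1-yl]ethan-1-one
Conditions: PdCl2 (10 mol%), CuCl (1 equiv), O2 (1 atm), DMF/H2O (7:1), rt
Reagents that add atoms: water, O
Why: Tsuji–Wacker oxidation, in which divalent palladium hydroxypalladates the monosubstituted vinyl group in the Markovnikov sense much faster than the 1,2-disubstituted and trisubstituted ring alkenes, should give the methyl ketone without touching C1.

Step 7
Reactants: 14 1-[(1S,7aR)-4,4,7a-trimethyl-2,4,7,7a-tetrahydro-1H-inden-1-yl]ethan-1-one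
Product: 15 1-[(1S,3aS,7aS)-4,4,7a-trimethyloctahydro-1H-inden-1-yl]ethan-1-one
Conditions: H2 (20 bar), Pd/C, EtOAc, rt
Reagents that add atoms: none
Why: Heterogeneous catalytic hydrogenation saturates C5=C6 and delivers hydrogen to C3=C3a on the face opposite to the angular methyl, the syn-axial C4 methyl and the C1 acetyl group, which sets C3a–H trans to the C7a methyl (trans-hydrindane) as in the hydrogenation of 14-ene steroids that carry a 17β side chain.

Step 8
Reactants: 15 1-[(1S,3aS,7aS)-4,4,7a-trimethyloctahydro-1H-inden-1-yl]ethan-1-one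
Product: 16 N′-{(1E)-1-[(1S,3aS,7aS)-4,4,7a-trimethyloctahydro-1H-inden-1-yl]ethylidene}-2,4,6-tri(propan-2-yl)benzenesulfonohydrazide
Conditions: 2,4,6-triisopropylbenzenesulfonyl hydrazide, cat. HCl, THF, rt
Reagents that add atoms: 2,4,6-tri(propan-2-yl)benzenesulfonohydrazide, NNS(=O)(=O)c1c(C(C)C)cc(C(C)C)cc1C(C)C
Why: Condensation to the trisylhydrazone (Shapiro precursor) should give the E isomer, which places N–H syn to the methyl group and so directs the later deprotonation to that methyl.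

Step 9
Reactants: 17 (4S)-4-benzyl-1,3-oxazolidin-2-one; 18 prop-2-enoyl chloride (acryloyl chloride)
Product: 19 (4S)-4-benzyl-3-(prop-2-enoyl)-1,3-oxazolidin-2-one
Conditions: MeMgBr (1.0 equiv), THF, 0 °C; then 18, −78 °C
Reagents that add atoms: none
Why: N-Acylation of the magnesiated oxazolidinone with the acid chloride is a standard way to the acrylimide and leaves the auxiliary stereocentre untouched.

Step 10
Reactants: 19 (4S)-4-benzyl-3-(prop-2-enoyl)-1,3-oxazolidin-2-one; 20 tert-butyl(dimethyl)(prop-2-en-1-yloxy)silane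
Product: 21 (4S)-4-benzyl-3-[(2E)-4-{[tert-butyl(dimethyl)silyl]oxy}but-2-enoyl]-1,3-oxazolidin-2-one
Conditions: second-generation Hoveyda–Grubbs catalyst RuCl2(H2IMes)(=CH–C6H4-2-OiPr) (5 mol%), 20 (3 equiv), CH2Cl2, 40 °C
Reagents that add atoms: none
Why: Olefin cross-metathesis between an electron-poor acrylimide and an allyl ether is a selective pairing that should give the E-enoyl imide.

Step 11
Reactants: 16 N′-{(1E)-1-[(1S,3aS,7aS)-4,4,7a-trimethyloctahydro-1H-inden-1-yl]ethylidene}-2,4,6-tri(propan-2-yl)benzenesulfonohydrazide; 21 (4S)-4-benzyl-3-[(2E)-4-{[tert-butyl(dimethyl)silyl]oxy}but-2-enoyl]-1,3-oxazolidin-2-one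
Product: 25 (4S)-4-benzyl-3-[(3R)-3-({[tert-butyl(dimethyl)silyl]oxy}methyl)-4-[(1R,3aS,7aS)-4,4,7a-trimethyloctahydro-1H-inden-1-yl]pent-4-enoyl]-1,3-oxazolidin-2-one, via alkenyllithium 22 (not isolated), via alkenylmagnesium bromide 23 (not isolated), via alkenylcopper 24 (not isolated)
Conditions: n-BuLi (2.1 equiv), THF, −78 to 0 °C; MgBr2·OEt2, −78 °C; CuBr·SMe2, −40 °C; then 21 (1.3 equiv), −40 to −10 °C; aqueous work-up
Reagents that add atoms: none
Why: The Shapiro reaction (dianion formation at the methyl group syn to N–H, then loss of sulfinate and N2) gives alkenyllithium 22, which after transmetallation adds 1,4 to the N-enoyl oxazolidinone under chelation control (magnesium bridges both carbonyls in the syn-s-cis conformer and benzyl shields one face), setting C9 as R.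

Step 12
Reactants: 25 (4S)-4-benzyl-3-[(3R)-3-({[tert-butyl(dimethyl)silyl]oxy}methyl)-4-[(1R,3aS,7aS)-4,4,7a-trimethyloctahydro-1H-inden-1-yl]pent-4-enoyl]-1,3-oxazolidin-2-one; 26 ethyl 2-oxoacetate (ethyl glyoxylate)
Product: 28 ethyl (2S,3S,4R)-3-{[(4S)-4-benzyl-2-oxo-1,3-oxazolidin-3-yl]carbonyl}-4-({[tert-butyl(dimethyl)silyl]oxy}methyl)-2-hydroxy-5-[(1R,3aS,7aS)-4,4,7a-trimethyloctahydro-1H-inden-1-yl]hex-5-enoate, via boron enolate 27 (not isolated)
Conditions: Bu2BOTf, i-Pr2NEt, CH2Cl2, 0 °C; 26 (freshly distilled), −78 to 0 °C; pH 7 buffer, MeOH, H2O2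
Reagents that add atoms: none
Why: Evans syn-aldol reaction, in which the Z-boron enolate 27 reacts with the glyoxylate through a Zimmerman–Traxler chair with the auxiliary dipole opposed so that the aldehyde enters opposite to benzyl, sets C4′ and C3′ 2,3-syn (trans on the later lactone) with the absolute sense needed next to C9.

Step 13
Reactants: 28 ethyl (2S,3S,4R)-3-{[(4S)-4-benzyl-2-oxo-1,3-oxazolidin-3-yl]carbonyl}-4-({[tert-butyl(dimethyl)silyl]oxy}methyl)-2-hydroxy-5-[(1R,3aS,7aS)-4,4,7a-trimethyloctahydro-1H-inden-1-yl]hex-5-enoate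
Product: 31 (3S,4R)-3-hydroxy-4-{(2R)-1-hydroxy-3-[(1R,3aS,7aS)-4,4,7a-trimethyloctahydro-1H-inden-1-yl]but-3-en-2-yl}oxolan-2-one, via hydroxy ester 29 (not isolated), via silyl ether lactone 30 (not isolated)
Conditions: NaBH4, THF/H2O (4:1), 0 °C; then 1 M HCl, THF, rt
Reagents that add atoms: none
Why: Reductive cleavage of the N-acyl oxazolidinone with NaBH4 (the exocyclic imide carbonyl is the most electrophilic one) gives primary alcohol 29, which lactonises onto the ethyl ester by 5-exo-trig acyl substitution to 30 before aqueous acid removes the primary silyl ether, and no stereocentre is affected.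

Step 14
Reactants: 31 (3S,4R)-3-hydroxy-4-{(2R)-1-hydroxy-3-[(1R,3aS,7aS)-4,4,7a-trimethyloctahydro-1H-inden-1-yl]but-3-en-2-yl}oxolan-2-one
Product: 32 (2R)-2-[(3R,4S)-4-hydroxy-5-oxooxolan-3-yl]-3-[(1R,3aS,7aS)-4,4,7a-trimethyloctahydro-1H-inden-1-yl]but-3-en-1-yl acetate (CNP0252518.2)
Conditions: AcCl (1.05 equiv), 2,4,6-collidine, CH2Cl2, −78 °C
Reagents that add atoms: acetyl chloride, CC(=O)Cl
Why: Selective O-acylation with acetyl chloride and a hindered pyridine base at low temperature should acetylate the primary C10 hydroxyl much faster than the hindered secondary C3′ hydroxyl next to the lactone carbonyl.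

**Compound list**

1 | 2-methylcyclopent-2-en-1-one | CC1=CCCC1=O | starting material
2 | vinylmagnesium bromide | C=C[Mg]Br | starting material
3 | 2-(iodomethyl)-4,4,5,5-tetramethyl-1,3,2-dioxaborolane | ICB1OC(C)(C)C(C)(C)O1 | starting material
4 | bromomagnesium (3R)-3-ethenyl-2-methylcyclopent-1-en-1-olate | C=C[C@H]1CCC(O[Mg]Br)=C1C | intermediate
5 | (2R,3R)-3-ethenyl-2-methyl-2-[(4,4,5,5-tetramethyl-1,3,2-dioxaborolan-2-yl)methyl]cyclopentan-1-one | C=C[C@H]1CCC(=O)[C@]1(C)CB2OC(C)(C)C(C)(C)O2 | intermediate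
6 | {[(1R,2R)-2-ethenyl-1-methyl-5-oxocyclopentyl]methyl}boronic acid | C=C[C@H]1CCC(=O)[C@]1(C)CB(O)O | intermediate
7 | 3-methylbut-2-enal | CC(C)=CC=O | starting material
8 | N′-[(1E)-3-methylbut-2-en-1-ylidene]-4-methylbenzenesulfonohydrazide | CC(C)=C/C=N/NS(=O)(=O)c1ccc(C)cc1 | intermediate
9 | 1-diazo-3-methylbut-2-ene | CC(C)=CC=[N+]=[N-] | intermediate
10 | {1-[(1R,2R)-2-ethenyl-1-methyl-5-oxocyclopentyl]-4-methylpent-3-en-2-yl}boronic acid (both epimers at the boron-bearing carbon) | C=C[C@H]1CCC(=O)[C@]1(C)CC(B(O)O)C=C(C)C | intermediate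
11 | (1R,3aS,7aR)-1-ethenyl-4,4,7a-trimethyl-1,2,3,4,7,7a-hexahydro-3aH-inden-3a-yl dihydrogen borate | C=C[C@H]1CC[C@]2(OB(O)O)C(C)(C)C=CC[C@]12C | intermediate
12 | (1R,3aS,7aR)-1-ethenyl-4,4,7a-trimethyl-1,2,3,4,7,7a-hexahydro-3aH-inden-3a-ol | C=C[C@H]1CC[C@]2(O)C(C)(C)C=CC[C@]12C | intermediate
13 | (1R,7aR)-1-ethenyl-4,4,7a-trimethyl-2,4,7,7a-tetrahydro-1H-indene | C=C[C@H]1CC=C2C(C)(C)C=CC[C@]12C | intermediate
14 | 1-[(1S,7aR)-4,4,7a-trimethyl-2,4,7,7a-tetrahydro-1H-inden-1-yl]ethan-1-one | CC(=O)[C@H]1CC=C2C(C)(C)C=CC[C@]12C | intermediate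
15 | 1-[(1S,3aS,7aS)-4,4,7a-trimethyloctahydro-1H-inden-1-yl]ethan-1-one | CC(=O)[C@H]1CC[C@H]2C(C)(C)CCC[C@]12C | intermediate
16 | N′-{(1E)-1-[(1S,3aS,7aS)-4,4,7a-trimethyloctahydro-1H-inden-1-yl]ethylidene}-2,4,6-tri(propan-2-yl)benzenesulfonohydrazide | C/C(=N\NS(=O)(=O)c1c(C(C)C)cc(C(C)C)cc1C(C)C)[C@H]1CC[C@H]2C(C)(C)CCC[C@]12C | intermediate
17 | (4S)-4-benzyl-1,3-oxazolidin-2-one | O=C1N[C@@H](Cc2ccccc2)CO1 | starting material
18 | prop-2-enoyl chloride | C=CC(=O)Cl | starting material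
19 | (4S)-4-benzyl-3-(prop-2-enoyl)-1,3-oxazolidin-2-one | C=CC(=O)N1[C@@H](Cc2ccccc2)COC1=O | intermediate
20 | tert-butyl(dimethyl)(prop-2-en-1-yloxy)silane | C=CCO[Si](C)(C)C(C)(C)C | starting material
21 | (4S)-4-benzyl-3-[(2E)-4-{[tert-butyl(dimethyl)silyl]oxy}but-2-enoyl]-1,3-oxazolidin-2-one | CC(C)(C)[Si](C)(C)OC/C=C/C(=O)N1[C@@H](Cc2ccccc2)COC1=O | intermediate
22 | 1-(4,4,7a-trimethyloctahydro-1H-inden-1-yl)ethenyllithium (ring configuration as in 15) | [Li]C(=C)[C@H]1CC[C@H]2C(C)(C)CCC[C@]12C | intermediate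
23 | bromo[1-(4,4,7a-trimethyloctahydro-1H-inden-1-yl)ethenyl]magnesium (ring configuration as in 15) | Br[Mg]C(=C)[C@H]1CC[C@H]2C(C)(C)CCC[C@]12C | intermediate
24 | [1-(4,4,7a-trimethyloctahydro-1H-inden-1-yl)ethenyl]copper (ring configuration as in 15) | [Cu]C(=C)[C@H]1CC[C@H]2C(C)(C)CCC[C@]12C | intermediate
25 | (4S)-4-benzyl-3-[(3R)-3-({[tert-butyl(dimethyl)silyl]oxy}methyl)-4-[(1R,3aS,7aS)-4,4,7a-trimethyloctahydro-1H-inden-1-yl]pent-4-enoyl]-1,3-oxazolidin-2-one | C=C([C@H]1CC[C@H]2C(C)(C)CCC[C@]12C)[C@H](CO[Si](C)(C)C(C)(C)C)CC(=O)N1[C@@H](Cc2ccccc2)COC1=O | intermediate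
26 | ethyl 2-oxoacetate | CCOC(=O)C=O | starting material
27 | dibutylboron (Z)-enolate of 25 | C=C([C@H]1CC[C@H]2C(C)(C)CCC[C@]12C)[C@H](CO[Si](C)(C)C(C)(C)C)/C=C(\OB(CCCC)CCCC)N1[C@@H](Cc2ccccc2)COC1=O | intermediate
28 | ethyl (2S,3S,4R)-3-{[(4S)-4-benzyl-2-oxo-1,3-oxazolidin-3-yl]carbonyl}-4-({[tert-butyl(dimethyl)silyl]oxy}methyl)-2-hydroxy-5-[(1R,3aS,7aS)-4,4,7a-trimethyloctahydro-1H-inden-1-yl]hex-5-enoate | C=C([C@H]1CC[C@H]2C(C)(C)CCC[C@]12C)[C@H](CO[Si](C)(C)C(C)(C)C)[C@H](C(=O)N1[C@@H](Cc2ccccc2)COC1=O)[C@H](O)C(=O)OCC | intermediate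
29 | ethyl (2S,3R,4R)-4-({[tert-butyl(dimethyl)silyl]oxy}methyl)-2-hydroxy-3-(hydroxymethyl)-5-[(1R,3aS,7aS)-4,4,7a-trimethyloctahydro-1H-inden-1-yl]hex-5-enoate | C=C([C@H]1CC[C@H]2C(C)(C)CCC[C@]12C)[C@H](CO[Si](C)(C)C(C)(C)C)[C@H](CO)[C@H](O)C(=O)OCC | intermediate
30 | (3S,4R)-4-{(2R)-1-{[tert-butyl(dimethyl)silyl]oxy}-3-[(1R,3aS,7aS)-4,4,7a-trimethyloctahydro-1H-inden-1-yl]but-3-en-2-yl}-3-hydroxyoxolan-2-one | C=C([C@H]1CC[C@H]2C(C)(C)CCC[C@]12C)[C@H](CO[Si](C)(C)C(C)(C)C)[C@@H]1COC(=O)[C@H]1O | intermediate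
31 | (3S,4R)-3-hydroxy-4-{(2R)-1-hydroxy-3-[(1R,3aS,7aS)-4,4,7a-trimethyloctahydro-1H-inden-1-yl]but-3-en-2-yl}oxolan-2-one | C=C([C@H]1CC[C@H]2C(C)(C)CCC[C@]12C)[C@H](CO)[C@@H]1COC(=O)[C@H]1O | intermediate
32 | (2R)-2-[(3R,4S)-4-hydroxy-5-oxooxolan-3-yl]-3-[(1R,3aS,7aS)-4,4,7a-trimethyloctahydro-1H-inden-1-yl]but-3-en-1-yl acetate | C=C([C@H]1CC[C@H]2C(C)(C)CCC[C@]12C)[C@H](COC(C)=O)[C@@H]1COC(=O)[C@H]1O | target

**Step count**

Total step count: 14. Longest linear sequence: 11 steps (steps 1, 2, 4, 5, 6, 7, 8, 11, 12, 13, 14).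

**Steps most likely to fail**

Step 4 (bears the label). What may go wrong: protodeboronation of the allylboronic acid intermediate, or failure of the boat-type allyl transfer to the ketone, so that the six-membered ring does not close. The fallback uses known chemistry, sets out from 5 and returns at 15. The C–B bond of 5 is oxidised (NaBO3·4H2O, THF/H2O) to (2S,3R)-3-ethenyl-2-(hydroxymethyl)-2-methylcyclopentan-1-one F1, and Dess–Martin periodinane converts this into (1S,2R)-2-ethenyl-1-methyl-5-oxocyclopentane-1-carbaldehyde F2. A Z-selective Wittig reaction with the ylide from (3-methylbut-3-en-1-yl)triphenylphosphonium bromide and NaHMDS forms C6=C7 and gives (2R,3R)-3-ethenyl-2-methyl-2-[(1Z)-4-methylpenta-1,4-dien-1-yl]cyclopentan-1-one F3. KHMDS/PhNTf2 then gives (4R,5R)-4-ethenyl-5-methyl-5-[(1Z)-4-methylpenta-1,4-dien-1-yl]cyclopent-1-en-1-yl trifluoromethanesulfonate F4. An intramolecular 6-exo reductive Heck cyclisation (Pd(OAc)2, PPh3, HCO2Na, DMF, 80 °C) forms C3a–C4, turns the isopropenyl CH2 into the second C4 methyl and gives (1R,7aR)-1-ethenyl-4,4,7a-trimethyl-2,4,5,7a-tetrahydro-1H-indene F5. Tsuji–Wacker oxidation (PdCl2, CuCl, O2) gives 1-[(1S,7aR)-4,4,7a-trimethyl-2,4,5,7a-tetrahydro-1H-inden-1-yl]ethan-1-one F6, and hydrogenation (H2, Pd/C) gives 15.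

Step 1. What may go wrong: poor enantioface selection in the copper-catalysed vinyl transfer to the α-substituted enone, or sluggish or O-selective alkylation of the magnesium enolate. The fallback sets out from 2 and returns at 5. Compound 2 is converted with 9-methoxy-9-borabicyclo[3.3.1]nonane into 9-ethenyl-9-borabicyclo[3.3.1]nonane F7. Rhodium-catalysed asymmetric 1,4-addition (Hayashi–Miyaura type, [Rh(OMe)(cod)]2 with the BINAP antipode that gives the R enolate) of F7 to cyclopent-2-en-1-one F8 gives the boron enolate 9-{[(3R)-3-ethenylcyclopent-1-en-1-yl]oxy}-9-borabicyclo[3.3.1]nonane F9. Treatment in the same flask with n-BuLi and iodomethane gives (2R,3R)-3-ethenyl-2-methylcyclopentan-1-one F10. This is converted (Me3SiCl, NaI, Et3N, MeCN) into the more substituted enol ether {[(3R)-3-ethenyl-2-methylcyclopent-1-en-1-yl]oxy}(trimethyl)silane F11. The lithium enolate released from F11 with MeLi is alkylated with 3 anti to the vinyl group to give 5.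

Step 5. What may go wrong: ionisation of the hindered tertiary sulfamate instead of syn-elimination, followed by a 1,2-methyl shift from C4 that is driven by formation of an allylic cation (C4–C5=C6). The fallback sets out from 12 and returns at 15, and changes the order so that C5=C6 is removed before the elimination. Tsuji–Wacker oxidation of 12 gives 1-[(1S,3aS,7aR)-3a-hydroxy-4,4,7a-trimethyl-2,3,3a,4,7,7a-hexahydro-1H-inden-1-yl]ethan-1-one F12. Hydrogenation (H2, 1 atm, Pd/C) saturates C5=C6 and gives 1-[(1S,3aS,7aR)-3a-hydroxy-4,4,7a-trimethyloctahydro-1H-inden-1-yl]ethan-1-one F13. Elimination (Burgess reagent, or SOCl2/pyridine at −20 °C), now without an allylic cation in reach, gives 1-[(1S,7aR)-4,4,7a-trimethyl-2,4,5,6,7,7a-hexahydro-1H-inden-1-yl]ethan-1-one F14, and a second hydrogenation under pressure gives 15.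

Further compounds
F1 | step 4 | (2S,3R)-3-ethenyl-2-(hydroxymethyl)-2-methylcyclopentan-1-one | C=C[C@H]1CCC(=O)[C@]1(C)CO
F2 | step 4 | (1S,2R)-2-ethenyl-1-methyl-5-oxocyclopentane-1-carbaldehyde | C=C[C@H]1CCC(=O)[C@]1(C)C=O
F3 | step 4 | (2R,3R)-3-ethenyl-2-methyl-2-[(1Z)-4-methylpenta-1,4-dien-1-yl]cyclopentan-1-one | C=C[C@H]1CCC(=O)[C@]1(C)/C=C\CC(C)=C
F4 | step 4 | (4R,5R)-4-ethenyl-5-methyl-5-[(1Z)-4-methylpenta-1,4-dien-1-yl]cyclopent-1-en-1-yl trifluoromethanesulfonate | C=C[C@H]1CC=C(OS(=O)(=O)C(F)(F)F)[C@]1(C)/C=C\CC(C)=C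
F5 | step 4 | (1R,7aR)-1-ethenyl-4,4,7a-trimethyl-2,4,5,7a-tetrahydro-1H-indene | C=C[C@H]1CC=C2C(C)(C)CC=C[C@]12C
F6 | step 4 | 1-[(1S,7aR)-4,4,7a-trimethyl-2,4,5,7a-tetrahydro-1H-inden-1-yl]ethan-1-one | CC(=O)[C@H]1CC=C2C(C)(C)CC=C[C@]12C
F7 | step 1 | 9-ethenyl-9-borabicyclo[3.3.1]nonane | C=CB1C2CCCC1CCC2
F8 | step 1 | cyclopent-2-en-1-one | O=C1C=CCC1
F9 | step 1 | 9-{[(3R)-3-ethenylcyclopent-1-en-1-yl]oxy}-9-borabicyclo[3.3.1]nonane | C=C[C@H]1CCC(OB2C3CCCC2CCC3)=C1
F10 | step 1 | (2R,3R)-3-ethenyl-2-methylcyclopentan-1-one | C=C[C@H]1CCC(=O)[C@@H]1C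
F11 | step 1 | {[(3R)-3-ethenyl-2-methylcyclopent-1-en-1-yl]oxy}(trimethyl)silane | C=C[C@H]1CCC(O[Si](C)(C)C)=C1C
F12 | step 5 | 1-[(1S,3aS,7aR)-3a-hydroxy-4,4,7a-trimethyl-2,3,3a,4,7,7a-hexahydro-1H-inden-1-yl]ethan-1-one | CC(=O)[C@H]1CC[C@]2(O)C(C)(C)C=CC[C@]12C
F13 | step 5 | 1-[(1S,3aS,7aR)-3a-hydroxy-4,4,7a-trimethyloctahydro-1H-inden-1-yl]ethan-1-one | CC(=O)[C@H]1CC[C@]2(O)C(C)(C)CCC[C@]12C
F14 | step 5 | 1-[(1S,7aR)-4,4,7a-trimethyl-2,4,5,6,7,7a-hexahydro-1H-inden-1-yl]ethan-1-one | CC(=O)[C@H]1CC=C2C(C)(C)CCC[C@]12C
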